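**Plan**

- Retrosynthesis: cut the Cα=Cβ bond of the enone (aldol addition/elimination with a 4-silyloxybenzaldehyde), then the C2–C3 bond of the dihydrofuran (carbene C–H insertion), then the O1–CH2 ether bond (oxirane opening by a phenol) and the C3a–CHO bond (ring formylation). This leads back to 2,4-dihydroxy-6-methoxyacetophenone.
- Enabling feature: in the 2,3-dihydrobenzofuran (O1, C2, C3, C3a, C4–C7, C7a) C3 is a benzylic methylene on C3a and C2 is an ether methine on O1. A carbene centred on C3 therefore has the two C–H bonds of an O1–CH2 group in a 1,5 relationship, and insertion into one of them closes the five-membered ring.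
- Forward order: the benzene ring is bought with acetyl, methoxy and both oxygens in place. The formyl carbon (later C3) and the O1 side chain are added, the aldehyde becomes a tosylhydrazone, the furan ring closes in step 6, the cinnamoyl chain is joined last and three silyl groups are removed.
- Stereochemistry: the only stereocentre, C2 (S), is set in step 6 by a chiral Rh(II) carboxylate that selects one of two enantiotopic hydrogens; it bears no acidic hydrogen and is not touched afterwards. The E alkene comes from the elimination in step 8.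

Key step: step 6

Assumption: the sense of induction of Rh2(PTAD)4 for a carbene carrying one aryl group and hydrogen is not secured by analogy alone; of the catalyst's two equally available enantiomers, the one that favours the (S)-product is meant. Compounds 1, 5 and 12 are taken as purchased.

**Route**

Step 1
Reactants: 1 1-(2,4-dihydroxy-6-methoxyphenyl)ethanone
Product: 3 3-acetyl-2,6-dihydroxy-4-methoxybenzaldehyde, via iminium chloride 2 (not isolated)
Conditions: POCl3 (1.1 equiv), DMF, EtOAc, 0 °C → rt; then H2O, 60 °C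
Reagents that add atoms: N,N-dimethylformamide, CN(C)C=O; water, O
Why: Vilsmeier–Haack formylation of an electron-rich phenol ring: the chloroiminium ion should attack the carbon between the two free hydroxyls, which is activated by both and by the para methoxy group and is less shielded than C5 beside the methoxy methyl, while one equivalent of reagent at low temperature leaves the acetyl group alone, and hydrolysis of iminium salt 2 releases the aldehyde.

Step 2
Reactants: 3 3-acetyl-2,6-dihydroxy-4-methoxybenzaldehyde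
Product: 4 3-acetyl-2-hydroxy-4-methoxy-6-[(triisopropylsilyl)oxy]benzaldehyde
Conditions: TIPSCl (1.05 equiv), imidazole, CH2Cl2, 0 °C → rt
Reagents that add atoms: chlorotri(propan-2-yl)silane (TIPSCl), CC(C)[Si](Cl)(C(C)C)C(C)C
Why: Site-selective silylation of a phenol: the bulky chlorosilane should take the hydroxyl that has only the formyl group as ortho neighbour, whereas the hydroxyl wedged between formyl and acetyl groups and hydrogen-bonded to the ketone stays free.

Step 3
Reactants: 4 3-acetyl-2-hydroxy-4-methoxy-6-[(triisopropylsilyl)oxy]benzaldehyde; 5 2,2-dimethyloxirane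
Product: 6 3-acetyl-2-(2-hydroxy-2-methylpropoxy)-4-methoxy-6-[(triisopropylsilyl)oxy]benzaldehyde
Conditions: 5 (5 equiv), K2CO3 (0.3 equiv), DMF, 70 °C, sealed tube
Reagents that add atoms: none
Why: Base-catalysed ring opening of an epoxide by a phenoxide (SN2 at the unsubstituted oxirane carbon): the acidic phenol is turned over by catalytic carbonate because the tertiary alkoxide formed is reprotonated by the next phenol, which keeps free alkoxide low and so spares the aryl silyl ether.

Step 4
Reactants: 6 3-acetyl-2-(2-hydroxy-2-methylpropoxy)-4-methoxy-6-[(triisopropylsilyl)oxy]benzaldehyde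
Product: 7 3-acetyl-4-methoxy-2-{2-methyl-2-[(triethylsilyl)oxy]propoxy}-6-[(triisopropylsilyl)oxy]benzaldehyde
Conditions: TESOTf, 2,6-lutidine, CH2Cl2, −78 → 0 °C
Reagents that add atoms: triethylsilyl trifluoromethanesulfonate (TESOTf), CC[Si](CC)(CC)OS(=O)(=O)C(F)(F)F
Why: Silylation of a tertiary alcohol with a silyl triflate and a hindered pyridine base at low temperature, which removes the O–H bond that a carbene would otherwise capture and leaves aldehyde, ketone and aryl silyl ether untouched.

Step 5
Reactants: 7 3-acetyl-4-methoxy-2-{2-methyl-2-[(triethylsilyl)oxy]propoxy}-6-[(triisopropylsilyl)oxy]benzaldehyde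
Product: 8 N'-[(E)-(3-acetyl-4-methoxy-2-{2-methyl-2-[(triethylsilyl)oxy]propoxy}-6-[(triisopropylsilyl)oxy]phenyl)methylidene]-4-methylbenzenesulfonohydrazide
Conditions: TsNHNH2 (1.05 equiv), MgSO4, THF, rt
Reagents that add atoms: 4-methylbenzenesulfonohydrazide, Cc1ccc(cc1)S(=O)(=O)NN
Why: Condensation of an aldehyde with a sulfonyl hydrazide to the E-hydrazone; the formyl group reacts at room temperature, whereas the acetyl group, flanked by two ortho oxygens and twisted out of conjugation, is too hindered to condense.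

Step 6
Reactants: 8 N'-[(E)-(3-acetyl-4-methoxy-2-{2-methyl-2-[(triethylsilyl)oxy]propoxy}-6-[(triisopropylsilyl)oxy]phenyl)methylidene]-4-methylbenzenesulfonohydrazide
Product: 11 1-[(2S)-6-methoxy-2-{2-[(triethylsilyl)oxy]propan-2-yl}-4-[(triisopropylsilyl)oxy]-2,3-dihydro-1-benzofuran-7-yl]ethanone, via hydrazone sodium salt 9 (not isolated), via aryldiazomethane 10 (not isolated)
Conditions: NaH (1.05 equiv), THF, 0 °C; then PhMe, Rh2(PTAD)4 (2 mol %, used as whichever enantiomer delivers (2S)-11), BnEt3NCl (10 mol %), 40 °C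
Reagents that add atoms: none
Why: Sodium hydride gives salt 9, which under phase-transfer catalysis loses toluenesulfinate at 40 °C (Bamford–Stevens fragmentation) and releases aryldiazomethane 10 slowly; rhodium(II) takes up the diazo carbon with loss of N2, and the electrophilic carbene draws hydride from the O–CH2 group through a three-centre, hydride-transfer-like transition state while the C2–C3 bond forms. The closest known reaction type is the Rh2(PTAD)4-catalysed insertion of hydrazone-derived donor carbenes of o-alkoxyaryl ketones into ether α-C–H bonds to give 2,3-dihydrobenzofurans, together with metal-carbene cyclisation of o-alkoxyaryl tosylhydrazone salts. The dihydrofuran ring closes by 1,5-C–H insertion along the array C3–C3a–C7a–O1–C2–H, the carbene carbon becoming C3 and the ether carbon C2. The C2 stereocentre is set by the chiral carboxylate ligands, which tell apart the two enantiotopic hydrogens of the O–CH2 group. The step needs insertion to outrun azine or stilbene formation and needs a single reactive C–H: slow release keeps the diazo concentration low, the O–CH2 group is the only oxygen-activated C–H 1,5 to the carbene because the C4 oxygen carries silicon and not an alkyl group, the tertiary hydroxyl is silylated so that no O–H insertion can occur, and the acetyl group is meta to the carbene carbon and cannot reach it.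

Step 7
Reactants: 11 1-[(2S)-6-methoxy-2-{2-[(triethylsilyl)oxy]propan-2-yl}-4-[(triisopropylsilyl)oxy]-2,3-dihydro-1-benzofuran-7-yl]ethanone; 12 4-[(tert-butyldimethylsilyl)oxy]benzaldehyde
Product: 13 3-{4-[(tert-butyldimethylsilyl)oxy]phenyl}-3-hydroxy-1-[(2S)-6-methoxy-2-{2-[(triethylsilyl)oxy]propan-2-yl}-4-[(triisopropylsilyl)oxy]-2,3-dihydro-1-benzofuran-7-yl]propan-1-one (both carbinol epimers)
Conditions: LiHMDS (1.1 equiv), THF, −78 °C; then 12; AcOH, −78 °C
Reagents that add atoms: none
Why: Directed aldol addition: the kinetic lithium enolate of the methyl ketone adds to the non-enolisable aldehyde at −78 °C under non-hydrolytic conditions that keep all three silyl ethers, and the new carbinol centre, formed as a mixture, disappears in the next step.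

Step 8
Reactants: 13 3-{4-[(tert-butyldimethylsilyl)oxy]phenyl}-3-hydroxy-1-[(2S)-6-methoxy-2-{2-[(triethylsilyl)oxy]propan-2-yl}-4-[(triisopropylsilyl)oxy]-2,3-dihydro-1-benzofuran-7-yl]propan-1-one
Product: 15 (2E)-3-{4-[(tert-butyldimethylsilyl)oxy]phenyl}-1-[(2S)-6-methoxy-2-{2-[(triethylsilyl)oxy]propan-2-yl}-4-[(triisopropylsilyl)oxy]-2,3-dihydro-1-benzofuran-7-yl]prop-2-en-1-one, via benzylic mesylate 14 (not isolated)
Conditions: MsCl, Et3N (excess), CH2Cl2, 0 °C → rt
Reagents that add atoms: none
Why: Dehydration by mesylation and E1cB elimination of the β-mesyloxy ketone 14 with triethylamine, which should give the conjugated enone as the thermodynamically favoured E isomer.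

Step 9
Reactants: 15 (2E)-3-{4-[(tert-butyldimethylsilyl)oxy]phenyl}-1-[(2S)-6-methoxy-2-{2-[(triethylsilyl)oxy]propan-2-yl}-4-[(triisopropylsilyl)oxy]-2,3-dihydro-1-benzofuran-7-yl]prop-2-en-1-one
Product: 16 (2E)-1-[(2S)-4-hydroxy-2-(2-hydroxypropan-2-yl)-6-methoxy-2,3-dihydro-1-benzofuran-7-yl]-3-(4-hydroxyphenyl)prop-2-en-1-one
Conditions: TBAF, AcOH (1:1, 4 equiv each), THF, 0 → 40 °C
Reagents that add atoms: none
Why: Fluoride-induced cleavage of two aryl silyl ethers and one tertiary alkyl silyl ether, driven by Si–F bond formation, with acetic acid buffering the phenoxides so that the enone is not exposed to strong base; C2 bears no acidic hydrogen and keeps its configuration.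

**Compound list**

1 | 1-(2,4-dihydroxy-6-methoxyphenyl)ethanone | COc1cc(O)cc(O)c1C(C)=O | starting material
2 | N-[(3-acetyl-2,6-dihydroxy-4-methoxyphenyl)methylidene]-N-methylmethanaminium chloride | COc1cc(O)c(C=[N+](C)C)c(O)c1C(C)=O.[Cl-] | intermediate
3 | 3-acetyl-2,6-dihydroxy-4-methoxybenzaldehyde | COc1cc(O)c(C=O)c(O)c1C(C)=O | intermediate
4 | 3-acetyl-2-hydroxy-4-methoxy-6-[(triisopropylsilyl)oxy]benzaldehyde | COc1cc(O[Si](C(C)C)(C(C)C)C(C)C)c(C=O)c(O)c1C(C)=O | intermediate
5 | 2,2-dimethyloxirane | CC1(C)CO1 | starting material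
6 | 3-acetyl-2-(2-hydroxy-2-methylpropoxy)-4-methoxy-6-[(triisopropylsilyl)oxy]benzaldehyde | COc1cc(O[Si](C(C)C)(C(C)C)C(C)C)c(C=O)c(OCC(C)(C)O)c1C(C)=O | intermediate
7 | 3-acetyl-4-methoxy-2-{2-methyl-2-[(triethylsilyl)oxy]propoxy}-6-[(triisopropylsilyl)oxy]benzaldehyde | COc1cc(O[Si](C(C)C)(C(C)C)C(C)C)c(C=O)c(OCC(C)(C)O[Si](CC)(CC)CC)c1C(C)=O | intermediate
8 | N'-[(E)-(3-acetyl-4-methoxy-2-{2-methyl-2-[(triethylsilyl)oxy]propoxy}-6-[(triisopropylsilyl)oxy]phenyl)methylidene]-4-methylbenzenesulfonohydrazide | COc1cc(O[Si](C(C)C)(C(C)C)C(C)C)c(/C=N/NS(=O)(=O)c2ccc(C)cc2)c(OCC(C)(C)O[Si](CC)(CC)CC)c1C(C)=O | intermediate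
9 | sodium salt of hydrazone 8 (deprotonated at the sulfonamide nitrogen) | COc1cc(O[Si](C(C)C)(C(C)C)C(C)C)c(/C=N/[N-]S(=O)(=O)c2ccc(C)cc2)c(OCC(C)(C)O[Si](CC)(CC)CC)c1C(C)=O.[Na+] | intermediate
10 | 1-{3-(diazomethyl)-6-methoxy-2-{2-methyl-2-[(triethylsilyl)oxy]propoxy}-4-[(triisopropylsilyl)oxy]phenyl}ethanone | COc1cc(O[Si](C(C)C)(C(C)C)C(C)C)c(C=[N+]=[N-])c(OCC(C)(C)O[Si](CC)(CC)CC)c1C(C)=O | intermediate
11 | 1-[(2S)-6-methoxy-2-{2-[(triethylsilyl)oxy]propan-2-yl}-4-[(triisopropylsilyl)oxy]-2,3-dihydro-1-benzofuran-7-yl]ethanone | COc1cc(O[Si](C(C)C)(C(C)C)C(C)C)c2c(c1C(C)=O)O[C@H](C(C)(C)O[Si](CC)(CC)CC)C2 | intermediate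
12 | 4-[(tert-butyldimethylsilyl)oxy]benzaldehyde | O=Cc1ccc(O[Si](C)(C)C(C)(C)C)cc1 | starting material
13 | 3-{4-[(tert-butyldimethylsilyl)oxy]phenyl}-3-hydroxy-1-[(2S)-6-methoxy-2-{2-[(triethylsilyl)oxy]propan-2-yl}-4-[(triisopropylsilyl)oxy]-2,3-dihydro-1-benzofuran-7-yl]propan-1-one (both carbinol epimers) | COc1cc(O[Si](C(C)C)(C(C)C)C(C)C)c2c(c1C(=O)CC(O)c1ccc(O[Si](C)(C)C(C)(C)C)cc1)O[C@H](C(C)(C)O[Si](CC)(CC)CC)C2 | intermediate
14 | 1-{4-[(tert-butyldimethylsilyl)oxy]phenyl}-3-[(2S)-6-methoxy-2-{2-[(triethylsilyl)oxy]propan-2-yl}-4-[(triisopropylsilyl)oxy]-2,3-dihydro-1-benzofuran-7-yl]-3-oxopropyl methanesulfonate (both epimers) | COc1cc(O[Si](C(C)C)(C(C)C)C(C)C)c2c(c1C(=O)CC(OS(C)(=O)=O)c1ccc(O[Si](C)(C)C(C)(C)C)cc1)O[C@H](C(C)(C)O[Si](CC)(CC)CC)C2 | intermediate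
15 | (2E)-3-{4-[(tert-butyldimethylsilyl)oxy]phenyl}-1-[(2S)-6-methoxy-2-{2-[(triethylsilyl)oxy]propan-2-yl}-4-[(triisopropylsilyl)oxy]-2,3-dihydro-1-benzofuran-7-yl]prop-2-en-1-one | COc1cc(O[Si](C(C)C)(C(C)C)C(C)C)c2c(c1C(=O)/C=C/c1ccc(O[Si](C)(C)C(C)(C)C)cc1)O[C@H](C(C)(C)O[Si](CC)(CC)CC)C2 | intermediate
16 | (2E)-1-[(2S)-4-hydroxy-2-(2-hydroxypropan-2-yl)-6-methoxy-2,3-dihydro-1-benzofuran-7-yl]-3-(4-hydroxyphenyl)prop-2-en-1-one | COc1cc(O)c2c(c1C(=O)/C=C/c1ccc(O)cc1)O[C@H](C(C)(C)O)C2 | target

**Step count and risks**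

Total step count: 9. Longest linear sequence: 9 steps (1 → 16).

Steps most likely to fail:

1. Step 6. The diazo compound may dimerise to azine or stilbene faster than rhodium takes it up. Hydride transfer from the O–CH2 group may be slow, because the neighbouring quaternary carbon carries an inductively withdrawing silyloxy group. The catalyst may also discriminate the two enantiotopic hydrogens poorly when the carbene carries hydrogen in place of a second substituent. The fallback forms the O1–C2 bond instead of C2–C3 and sets out from 1. C-prenylation between the two hydroxyls (1-bromo-3-methylbut-2-ene, DBU, THF) should give 1-[2,4-dihydroxy-6-methoxy-3-(3-methylbut-2-en-1-yl)phenyl]ethanone F1, in modest yield at best. Silylation of its non-chelated hydroxyl (TIPSCl, imidazole) gives 1-{2-hydroxy-6-methoxy-3-(3-methylbut-2-en-1-yl)-4-[(triisopropylsilyl)oxy]phenyl}ethanone F2. Shi epoxidation, with the enantiomer of the ketone catalyst that delivers the (R)-epoxide, gives 1-{3-{[(2R)-3,3-dimethyloxiran-2-yl]methyl}-2-hydroxy-6-methoxy-4-[(triisopropylsilyl)oxy]phenyl}ethanone F3. DBU in THF then lets the remaining phenol open the oxirane 5-exo with inversion, giving 1-{(2S)-2-(2-hydroxypropan-2-yl)-6-methoxy-4-[(triisopropylsilyl)oxy]-2,3-dihydro-1-benzofuran-7-yl}ethanone F4. Silylation with TESOTf and 2,6-lutidine brings the sequence back to the route at 11.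

2. Step 3. Attack of the doubly ortho-substituted, chelated phenoxide on the oxirane may be slow, and at the temperature needed the aryl silyl group may be lost or transferred and the acetyl and formyl groups may undergo aldol self-condensation. The fallback sets out from 4 and uses a far more reactive allylic electrophile. 3-Bromo-2-methylprop-1-ene with K2CO3 in acetone at 50 °C should give 3-acetyl-4-methoxy-2-[(2-methylprop-2-en-1-yl)oxy]-6-[(triisopropylsilyl)oxy]benzaldehyde F5. Markovnikov Mukaiyama hydration of its 1,1-disubstituted alkene (Co(acac)2, PhSiH3, O2, THF) then gives the tertiary alcohol, which is compound 6.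

3. Step 1. Formylation at C5, between the hydroxyl and the methoxy group, may compete with attack between the two hydroxyls, and the reagent may attack the acetyl group. The fallback sets out from 1 and reverses the order so that the site is fixed by the mechanism. Silylation of the non-chelated hydroxyl (TIPSCl, imidazole) gives 1-{2-hydroxy-6-methoxy-4-[(triisopropylsilyl)oxy]phenyl}ethanone F6. Magnesium-mediated ortho-formylation of the one remaining phenol (MgCl2, Et3N, paraformaldehyde, MeCN, reflux; Casnati–Skattebøl reaction) can only enter its single free ortho position and gives compound 4, so step 2 is no longer needed.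

**Further compounds**

F1 | step 6 | 1-[2,4-dihydroxy-6-methoxy-3-(3-methylbut-2-en-1-yl)phenyl]ethanone | COc1cc(O)c(CC=C(C)C)c(O)c1C(C)=O
F2 | step 6 | 1-{2-hydroxy-6-methoxy-3-(3-methylbut-2-en-1-yl)-4-[(triisopropylsilyl)oxy]phenyl}ethanone | COc1cc(O[Si](C(C)C)(C(C)C)C(C)C)c(CC=C(C)C)c(O)c1C(C)=O
F3 | step 6 | 1-{3-{[(2R)-3,3-dimethyloxiran-2-yl]methyl}-2-hydroxy-6-methoxy-4-[(triisopropylsilyl)oxy]phenyl}ethanone | COc1cc(O[Si](C(C)C)(C(C)C)C(C)C)c(C[C@H]2OC2(C)C)c(O)c1C(C)=O
F4 | step 6 | 1-{(2S)-2-(2-hydroxypropan-2-yl)-6-methoxy-4-[(triisopropylsilyl)oxy]-2,3-dihydro-1-benzofuran-7-yl}ethanone | COc1cc(O[Si](C(C)C)(C(C)C)C(C)C)c2c(c1C(C)=O)O[C@H](C(C)(C)O)C2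
F5 | step 3 | 3-acetyl-4-methoxy-2-[(2-methylprop-2-en-1-yl)oxy]-6-[(triisopropylsilyl)oxy]benzaldehyde | COc1cc(O[Si](C(C)C)(C(C)C)C(C)C)c(C=O)c(OCC(C)=C)c1C(C)=O
F6 | step 1 | 1-{2-hydroxy-6-methoxy-4-[(triisopropylsilyl)oxy]phenyl}ethanone | COc1cc(O[Si](C(C)C)(C(C)C)C(C)C)cc(O)c1C(C)=O
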